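The disconnection cuts two bonds of the upper (epiafzelechin) unit at once: the interflavan bond C4–C6' and the ring C bond C2–C3. Both form in one operation when a trans-2-aryl-2,3-dihydrobenzofuran-3-carbaldehyde is silyl-activated: C2, which carries O1 and ring B, shifts from the benzylic ring carbon to the formyl carbon. The formyl carbon thereby becomes C3 with its oxygen, the furan ring grows into pyran ring C, and the former ring carbon becomes a C4 cation that the phloroglucinol ring A (oxygens at C5, C7 and C8a) stabilises and that C6' of an 8-bromo epicatechin ether captures. The aldehyde stems from an enantioenriched flavanone by oxidative ring contraction.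

Key step: step 7

Remark: flavan numbering is used for the dimers (primes mark the lower unit) and benzofuran numbering for 6 and 7. Assumption: the (S)-diphosphine in step 2 is taken to give the 2S flavanone; if the sense of induction is the opposite, its antipode is used.

Step 1
Reactants: 1 1-[2,4-bis(benzyloxy)-6-hydroxyphenyl]ethan-1-one
Product: 3 5,7-bis(benzyloxy)-4H-chromen-4-one, via enaminone 2 (not isolated)
Conditions: Me2NCH(OMe)2, toluene, 100 °C; then AcOH, 90 °C
Reagents that add atoms: N,N-dimethylformamide dimethyl acetal, COC(OC)N(C)C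
Why: Condensation of the acetyl methyl group with the formamide acetal gives an enaminone whose phenol adds to the β-carbon and expels dimethylamine under acid (enaminone route to chromones), with no stereocenter formed.

Step 2
Reactants: 3 5,7-bis(benzyloxy)-4H-chromen-4-one; 4 [4-(benzyloxy)phenyl]boronic acid
Product: 5 (2S)-5,7-bis(benzyloxy)-2-[4-(benzyloxy)phenyl]-2,3-dihydro-4H-chromen-4-one
Conditions: [Rh(OH)(cod)]2 (cat.), (S)-MeO-F12-BIPHEP (cat.), toluene/H2O, 40 °C
Reagents that add atoms: none
Why: Rhodium-catalysed asymmetric 1,4-addition of an arylboronic acid to a chromone (Hayashi–Miyaura reaction) should set C2 as S, the electron-poor atropisomeric diphosphine (S)-2,2'-bis[bis(3,4,5-trifluorophenyl)phosphino]-6,6'-dimethoxybiphenyl controlling the face of aryl transfer.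

Step 3
Reactants: 5 (2S)-5,7-bis(benzyloxy)-2-[4-(benzyloxy)phenyl]-2,3-dihydro-4H-chromen-4-one
Product: 6 methyl (2S,3S)-4,6-bis(benzyloxy)-2-[4-(benzyloxy)phenyl]-2,3-dihydro-1-benzofuran-3-carboxylate (2,3-trans)
Conditions: PhI(OAc)2 (1.1 equiv), H2SO4 (cat.), HC(OMe)3, rt; aqueous work-up
Reagents that add atoms: trimethyl orthoformate, COC(OC)OC; water, O
Why: In this oxidative ring contraction of flavanones with a trivalent iodine reagent, the enol ether formed with the orthoformate is attacked by the iodane at C3 and the electron-rich ring A carbon migrates from C4 to C3 with loss of PhI, so that C4 ends as the methyl ester, C2 stays untouched and the new stereocenter should take the more stable trans arrangement.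

Step 4
Reactants: 6 methyl (2S,3S)-4,6-bis(benzyloxy)-2-[4-(benzyloxy)phenyl]-2,3-dihydro-1-benzofuran-3-carboxylate
Product: 7 (2S,3S)-4,6-bis(benzyloxy)-2-[4-(benzyloxy)phenyl]-2,3-dihydro-1-benzofuran-3-carbaldehyde (2,3-trans)
Conditions: i-Bu2AlH (1.1 equiv), CH2Cl2, −78 °C; aqueous KNaC4H4O6; crude product used at once
Reagents that add atoms: none
Why: Partial ester reduction with i-Bu2AlH at −78 °C should stop at the aluminium hemiacetal, which releases the aldehyde on work-up, both stereocenters being untouched and trans being the stable arrangement at the epimerisable C3.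

Step 5
Reactants: 8 (−)-epicatechin
Product: 9 5,7,3',4'-tetra-O-benzyl-(−)-epicatechin, (2R,3R)
Conditions: BnBr (4.4 equiv), K2CO3, DMF, 0 °C to rt
Reagents that add atoms: benzyl bromide, BrCc1ccccc1
Why: Williamson etherification should alkylate the four phenols and leave the far less acidic secondary 3-hydroxyl free, with no stereocenter touched.

Step 6
Reactants: 9 5,7,3',4'-tetra-O-benzyl-(−)-epicatechin
Product: 10 8-bromo-5,7,3',4'-tetra-O-benzyl-(−)-epicatechin, (2R,3R)
Conditions: NBS (1.0 equiv), CH2Cl2, −78 °C to rt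
Reagents that add atoms: N-bromosuccinimide, O=C1CCC(=O)N1Br
Why: Electrophilic aromatic bromination should occur at C8, the most nucleophilic position of the 5,7-dialkoxy ring A, which leaves C6 as the only free nucleophilic site for step 7.

Step 7
Reactants: 7 (2S,3S)-4,6-bis(benzyloxy)-2-[4-(benzyloxy)phenyl]-2,3-dihydro-1-benzofuran-3-carbaldehyde; 10 8-bromo-5,7,3',4'-tetra-O-benzyl-(−)-epicatechin
Product: 13 5,7,4'-tri-O-benzyl-(−)-epiafzelechin-(4β→6)-8-bromo-5,7,3',4'-tetra-O-benzyl-(−)-epicatechin, via chroman-4-ylium triflate 11 (not isolated), via 3-O-trimethylsilyl ether 12 (not isolated)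
Conditions: 10 (3 equiv), Me3SiOTf (1.5 equiv), 4 Å MS, CH2Cl2, −78 to −40 °C, slow addition of 7; aq. NaHCO3; then K2CO3 (cat.), MeOH, 0 °C
Reagents that add atoms: none
Why: Proposed new method: O-silylation of the formyl group of 7 gives a silyloxycarbenium ion; the C2–C3 bond of the dihydrobenzofuran, pushed by the O1 lone pair and the 4-benzyloxyphenyl group on C2, then shifts to the formyl carbon, so that this carbon becomes C3 of the flavan with its oxygen, the five-membered ring grows into pyran ring C, and the former benzylic ring carbon becomes the C4 cation 11, which C6 of 10 captures by Friedel–Crafts alkylation before 12 is desilylated. The closest known reaction types are the acid-promoted 1,2-shift of α-branched aldehydes (aldehyde–ketone rearrangement, known as a ring expansion of cycloalkanecarbaldehydes), the semipinacol ring contraction of β-oxygenated benzylic cations read backwards, and the Me3SiOTf-mediated coupling of flavan C4 cations with flavan-3-ol nucleophiles. Ring C is not closed by a cyclisation but by ring enlargement through a suprafacial 1,2-carbon shift, driven by the change from an oxocarbenium ion to a benzylic cation that ring A stabilises through the oxygens at C5, C7 and C8a, and by the loss of five-ring strain. C2 migrates with retention and keeps the configuration set in step 2; C3 is set by the carbonyl face that accepts C2, and the rotamer of trans-7 in which the bulky silylated oxygen points away from ring carbon C3a and its peri benzyloxy group (the monodentate silyl group cannot chelate) should give the 2,3-cis arrangement; C4 is set by attack of 10 on the face opposite to the 3-silyloxy and 2-aryl groups (4β). The step needs the shift of C2 to win over hydride and aryl shifts (O1 push and strain release should secure this), attack of 10 at C6 only (secured by the bromine at C8), and capture by 10 and not by ring A of unreacted 7 (secured by the excess of 10 and the slow addition of 7).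

Step 8
Reactants: 13 5,7,4'-tri-O-benzyl-(−)-epiafzelechin-(4β→6)-8-bromo-5,7,3',4'-tetra-O-benzyl-(−)-epicatechin; 14 3,4,5-tris(benzyloxy)benzoic acid
Product: 15 3,3'-bis-O-[3,4,5-tris(benzyloxy)benzoyl] derivative of 13
Conditions: 14 (4 equiv), DCC, DMAP, CH2Cl2, rt
Reagents that add atoms: none
Why: Steglich esterification should acylate both secondary 3-hydroxyls at oxygen, so that the C3 and C3' configurations are retained.

Step 9
Reactants: 15 3,3'-bis-O-[3,4,5-tris(benzyloxy)benzoyl] derivative of 13
Product: 16 (−)-epiafzelechin 3-O-gallate-(4β→6)-(−)-epicatechin 3-O-gallate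
Conditions: H2 (1 atm), Pd(OH)2/C, Et3N, THF/MeOH/H2O, rt
Reagents that add atoms: none
Why: Hydrogenolysis over Pd(OH)2/C should cleave all thirteen benzyl ethers and, with Et3N present, the aryl C–Br bond, while the gallate esters, the stereocenters and the acid-sensitive interflavan bond stay intact.

Compound list
1 | 1-[2,4-bis(benzyloxy)-6-hydroxyphenyl]ethan-1-one | CC(=O)c1c(O)cc(OCc2ccccc2)cc1OCc1ccccc1 | starting material
2 | (E)-1-[2,4-bis(benzyloxy)-6-hydroxyphenyl]-3-(dimethylamino)prop-2-en-1-one | CN(C)/C=C/C(=O)c1c(O)cc(OCc2ccccc2)cc1OCc1ccccc1 | intermediate (not isolated)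
3 | 5,7-bis(benzyloxy)-4H-chromen-4-one | O=c1ccoc2cc(OCc3ccccc3)cc(OCc3ccccc3)c12 | intermediate
4 | [4-(benzyloxy)phenyl]boronic acid | OB(O)c1ccc(OCc2ccccc2)cc1 | starting material
5 | (2S)-5,7-bis(benzyloxy)-2-[4-(benzyloxy)phenyl]-2,3-dihydro-4H-chromen-4-one | O=C1C[C@@H](c2ccc(OCc3ccccc3)cc2)Oc2cc(OCc3ccccc3)cc(OCc3ccccc3)c21 | intermediate
6 | methyl (2S,3S)-4,6-bis(benzyloxy)-2-[4-(benzyloxy)phenyl]-2,3-dihydro-1-benzofuran-3-carboxylate (trans) | COC(=O)[C@@H]1[C@@H](c2ccc(OCc3ccccc3)cc2)Oc2cc(OCc3ccccc3)cc(OCc3ccccc3)c21 | intermediate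
7 | (2S,3S)-4,6-bis(benzyloxy)-2-[4-(benzyloxy)phenyl]-2,3-dihydro-1-benzofuran-3-carbaldehyde (trans) | O=C[C@@H]1[C@@H](c2ccc(OCc3ccccc3)cc2)Oc2cc(OCc3ccccc3)cc(OCc3ccccc3)c21 | intermediate
8 | (−)-epicatechin, (2R,3R) | O[C@@H]1Cc2c(O)cc(O)cc2O[C@@H]1c1ccc(O)c(O)c1 | starting material
9 | 5,7,3',4'-tetra-O-benzyl-(−)-epicatechin, (2R,3R) | O[C@@H]1Cc2c(OCc3ccccc3)cc(OCc3ccccc3)cc2O[C@@H]1c1ccc(OCc2ccccc2)c(OCc2ccccc2)c1 | intermediate
10 | 8-bromo-5,7,3',4'-tetra-O-benzyl-(−)-epicatechin, (2R,3R) | O[C@@H]1Cc2c(OCc3ccccc3)cc(OCc3ccccc3)c(Br)c2O[C@@H]1c1ccc(OCc2ccccc2)c(OCc2ccccc2)c1 | intermediate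
11 | (2R,3R)-5,7-bis(benzyloxy)-2-[4-(benzyloxy)phenyl]-3-[(trimethylsilyl)oxy]chroman-4-ylium trifluoromethanesulfonate (2,3-cis) | C[Si](C)(C)O[C@@H]1[CH+]c2c(OCc3ccccc3)cc(OCc3ccccc3)cc2O[C@@H]1c1ccc(OCc2ccccc2)cc1.[O-]S(=O)(=O)C(F)(F)F | intermediate (not isolated)
12 | 3-O-trimethylsilyl ether of 13 (upper unit) | C[Si](C)(C)O[C@@H]1[C@@H](c2c(OCc3ccccc3)c(Br)c3c(c2OCc2ccccc2)C[C@@H](O)[C@@H](c2ccc(OCc4ccccc4)c(OCc4ccccc4)c2)O3)c2c(OCc3ccccc3)cc(OCc3ccccc3)cc2O[C@@H]1c1ccc(OCc2ccccc2)cc1 | intermediate (not isolated)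
13 | 5,7,4'-tri-O-benzyl-(−)-epiafzelechin-(4β→6)-8-bromo-5,7,3',4'-tetra-O-benzyl-(−)-epicatechin; upper unit 2R,3R with the C4–aryl bond trans to the 3-hydroxyl and to ring B, lower unit 2R,3R | O[C@@H]1[C@@H](c2c(OCc3ccccc3)c(Br)c3c(c2OCc2ccccc2)C[C@@H](O)[C@@H](c2ccc(OCc4ccccc4)c(OCc4ccccc4)c2)O3)c2c(OCc3ccccc3)cc(OCc3ccccc3)cc2O[C@@H]1c1ccc(OCc2ccccc2)cc1 | intermediate
14 | 3,4,5-tris(benzyloxy)benzoic acid | OC(=O)c1cc(OCc2ccccc2)c(OCc2ccccc2)c(OCc2ccccc2)c1 | starting material
15 | 3,3'-bis-O-[3,4,5-tris(benzyloxy)benzoyl] derivative of 13 (same configurations) | O=C(O[C@@H]1[C@@H](c2c(OCc3ccccc3)c(Br)c3c(c2OCc2ccccc2)C[C@@H](OC(=O)c2cc(OCc4ccccc4)c(OCc4ccccc4)c(OCc4ccccc4)c2)[C@@H](c2ccc(OCc4ccccc4)c(OCc4ccccc4)c2)O3)c2c(OCc3ccccc3)cc(OCc3ccccc3)cc2O[C@@H]1c1ccc(OCc2ccccc2)cc1)c1cc(OCc2ccccc2)c(OCc2ccccc2)c(OCc2ccccc2)c1 | intermediate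
16 | (−)-epiafzelechin 3-O-gallate-(4β→6)-(−)-epicatechin 3-O-gallate; upper unit 2R,3R,4S, lower unit 2R,3R | O=C(O[C@@H]1[C@@H](c2c(O)cc3c(c2O)C[C@@H](OC(=O)c2cc(O)c(O)c(O)c2)[C@@H](c2ccc(O)c(O)c2)O3)c2c(O)cc(O)cc2O[C@@H]1c1ccc(O)cc1)c1cc(O)c(O)c(O)c1 | target

Total step count: 9. Longest linear sequence: 7 steps (steps 1, 2, 3, 4, 7, 8, 9).

Steps most likely to fail

1. Step 7. After silyl activation, a 1,2-hydride shift followed by proton loss (aromatisation to the benzofuran) or participation of the ring A aryl group may outrun the shift of C2. C2 may also add to the other carbonyl face, which would give the 2,3-trans series. The free ring A positions of unreacted 7, or direct attack of 10 on the activated formyl carbon, may compete with capture of the cation. Reversible opening of the O1–C2 bond may erode the C2 configuration. The fallback uses known chemistry only; it sets out from 10 and comes back to the route at 13. Commercial (−)-epiafzelechin F1 is benzylated (BnBr, K2CO3, DMF) to 5,7,4'-tri-O-benzyl-(−)-epiafzelechin F2. Benzylic oxidation of F2 with DDQ in the presence of 2-ethoxyethanol (CH2Cl2, rt) should give the 4β-(2-ethoxyethoxy) ether F3. F3 and 10 (excess) are then coupled with Me3SiOTf in CH2Cl2 at −78 °C; the C4 cation should again be attacked by C6 of 10 on the face opposite to the 3-hydroxyl, which gives 13.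

2. Step 3. Migration of the electron-rich ring B aryl group from C2 to C3 (isoflavone formation), dehydrogenation to the flavone, attack of the iodane on the electron-rich ring A of the product, or acid-induced ring opening to the chalcone with loss of the C2 configuration may compete with the ring contraction. The fallback sets out from 5 and comes back at 6 by a Wolff ring contraction. Detrifluoroacetylative diazo transfer (LiN(SiMe3)2, CF3CO2CH2CF3, THF, −78 °C, to keep the enolate from opening; then MsN3, Et3N, MeCN) should give (2R)-5,7-bis(benzyloxy)-2-[4-(benzyloxy)phenyl]-3-diazo-2,3-dihydro-4H-chromen-4-one F4, in which C2 is unchanged in space and only the descriptor changes. Irradiation of F4 in MeOH should trigger loss of N2, shift of the ring A carbon to the carbene carbon and capture of the ketene by MeOH. Brief equilibration with catalytic DBU should then give the trans ester 6.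

3. Step 2. Aryl transfer to the hindered, electron-rich 5-benzyloxychromone may be slow, protodeboronation of 4 may consume the boronic acid, and the facial selectivity may be insufficient. The fallback sets out from 1 and comes back at 5. Claisen–Schmidt condensation of 1 with 4-(benzyloxy)benzaldehyde (KOH, EtOH) should give the chalcone F5. Intramolecular oxa-Michael addition (NaOAc, EtOH, reflux) should give the racemic flavanone F6. Kinetic resolution by asymmetric transfer hydrogenation (RuCl(p-cymene)(TsDPEN), HCO2H/Et3N, with the catalyst enantiomer that reduces the 2R ketone faster) should convert the unwanted enantiomer into the cis-(2R,4R)-flavan-4-ol F7 and leave (2S)-5, which is separated by chromatography.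

Further compounds
F1 | step 7 | (−)-epiafzelechin, (2R,3R) | O[C@@H]1Cc2c(O)cc(O)cc2O[C@@H]1c1ccc(O)cc1
F2 | step 7 | 5,7,4'-tri-O-benzyl-(−)-epiafzelechin, (2R,3R) | O[C@@H]1Cc2c(OCc3ccccc3)cc(OCc3ccccc3)cc2O[C@@H]1c1ccc(OCc2ccccc2)cc1
F3 | step 7 | 4β-(2-ethoxyethoxy)-5,7,4'-tri-O-benzyl-(−)-epiafzelechin (4-alkoxy group trans to the 3-hydroxyl) | O[C@@H]1[C@@H](OCCOCC)c2c(OCc3ccccc3)cc(OCc3ccccc3)cc2O[C@@H]1c1ccc(OCc2ccccc2)cc1
F4 | step 3 | (2R)-5,7-bis(benzyloxy)-2-[4-(benzyloxy)phenyl]-3-diazo-2,3-dihydro-4H-chromen-4-one | O=C1C(=[N+]=[N-])[C@@H](c2ccc(OCc3ccccc3)cc2)Oc2cc(OCc3ccccc3)cc(OCc3ccccc3)c21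
F5 | step 2 | (E)-1-[2,4-bis(benzyloxy)-6-hydroxyphenyl]-3-[4-(benzyloxy)phenyl]prop-2-en-1-one | O=C(/C=C/c1ccc(OCc2ccccc2)cc1)c1c(O)cc(OCc2ccccc2)cc1OCc1ccccc1
F6 | step 2 | racemic 5,7-bis(benzyloxy)-2-[4-(benzyloxy)phenyl]-2,3-dihydro-4H-chromen-4-one | O=C1CC(c2ccc(OCc3ccccc3)cc2)Oc2cc(OCc3ccccc3)cc(OCc3ccccc3)c21
F7 | step 2 | cis-(2R,4R)-5,7-bis(benzyloxy)-2-[4-(benzyloxy)phenyl]chroman-4-ol | O[C@@H]1C[C@H](c2ccc(OCc3ccccc3)cc2)Oc2cc(OCc3ccccc3)cc(OCc3ccccc3)c21
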